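## Retrosynthetic overview

1. Target ⇐ chelation-controlled 5-O-demethylation of 4'-hydroxy-5,6,7,8,3',5'-hexamethoxyflavone ⇐ hydrogenolysis of its 4'-O-benzyl ether.
2. Pyranone ring C is the only ring built and is formed last (rings A and B are bought arenes) ⇐ I2/DMSO oxidative cyclisation of a 2'-hydroxychalcone.
3. Chalcone ⇐ intermolecular Claisen–Schmidt aldol condensation (key C–C bond, the future C2–C3) between the ring A methyl ketone and the ring B aldehyde.
4. Ring A ketone ⇐ 3,4,5-trimethoxyphenol (C-acetylation, bromination, copper-catalysed methoxylation); ring B aldehyde ⇐ syringaldehyde (O-benzylation).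

Assumption: the target has no stereocentre (it is achiral), so "single enantiomer" needs no stereocontrol. The E-alkene and the racemic sp3 centres of transient intermediates all disappear before the end.

## Route

Step 1
Reactants: 1 3,4,5-trimethoxyphenol
Product: 3 1-(6-hydroxy-2,3,4-trimethoxyphenyl)ethanone, via difluoroboron chelate 2 (not isolated)
Conditions: AcOH, BF3·OEt2 (3 equiv), 90 °C, 2 h; then H2O/EtOH, 60 °C, 1 h
Reagents that add atoms: acetic acid, CC(=O)O
Why: BF3-mediated Friedel–Crafts (Fries-type) C-acetylation can only go ortho to the phenol OH, because the para position carries OMe and the two ortho sites are equivalent; the ketone is trapped as its O,O-difluoroboron chelate, which the aqueous work-up hydrolyses.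

Step 2
Reactants: 3 1-(6-hydroxy-2,3,4-trimethoxyphenyl)ethanone
Product: 4 1-(3-bromo-2-hydroxy-4,5,6-trimethoxyphenyl)ethanone
Conditions: NBS (1.05 equiv), MeCN, 0 °C to rt, 1 h
Reagents that add atoms: N-bromosuccinimide, O=C1CCC(=O)N1Br
Why: Electrophilic aromatic bromination hits the single remaining ring CH, which is activated ortho to OH and para to OMe, far faster than the methyl ketone under non-acidic conditions.

Step 3
Reactants: 4 1-(3-bromo-2-hydroxy-4,5,6-trimethoxyphenyl)ethanone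
Product: 5 1-(2-hydroxy-3,4,5,6-tetramethoxyphenyl)ethanone
Conditions: NaOMe (25 wt % in MeOH, 8 equiv), CuBr (0.2 equiv), DMF, 110 °C, N2, 5 h; then 2 M HCl
Reagents that add atoms: sodium methoxide, C[O-].[Na+]
Why: Ullmann-type methoxylation catalysed by CuBr (monovalent copper) replaces Br by OMe as in the classical 5-bromovanillin to syringaldehyde conversion; the ortho phenoxide keeps the acetyl group deactivated toward self-condensation.

Step 4
Reactants: 6 syringaldehyde (4-hydroxy-3,5-dimethoxybenzaldehyde)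
Product: 7 4-(benzyloxy)-3,5-dimethoxybenzaldehyde
Conditions: BnBr (1.2 equiv), K2CO3 (2 equiv), DMF, 60 °C, 4 h
Reagents that add atoms: benzyl bromide, BrCc1ccccc1
Why: Williamson etherification masks the phenol so that the aldehyde stays electrophilic under KOH in the next step; the benzyl ether survives base and I2/DMSO and is removed later by hydrogenolysis.

Step 5
Reactants: 5 1-(2-hydroxy-3,4,5,6-tetramethoxyphenyl)ethanone; 7 4-(benzyloxy)-3,5-dimethoxybenzaldehyde (1.1 equiv)
Product: 9 (E)-3-[4-(benzyloxy)-3,5-dimethoxyphenyl]-1-(2-hydroxy-3,4,5,6-tetramethoxyphenyl)prop-2-en-1-one, via racemic aldol adduct 8 (not isolated)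
Conditions: KOH (50 % aq., 10 equiv), EtOH, rt, 48 h; then 2 M HCl to pH 3
Reagents that add atoms: none
Why: Claisen–Schmidt crossed aldol condensation, in which only the ketone can enolise and the aldehyde cannot; E1cB dehydration of the racemic β-hydroxy ketone gives the thermodynamic E-enone, so its stereocentre is lost.

Step 6
Reactants: 9 (E)-3-[4-(benzyloxy)-3,5-dimethoxyphenyl]-1-(2-hydroxy-3,4,5,6-tetramethoxyphenyl)prop-2-en-1-one
Product: 12 2-[4-(benzyloxy)-3,5-dimethoxyphenyl]-5,6,7,8-tetramethoxy-4H-chromen-4-one, via racemic flavanone 10 (not isolated), via racemic 3-iodoflavanone 11 (not isolated)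
Conditions: I2 (0.1 equiv), DMSO, 120 °C, 3 h; then aq. Na2S2O3
Reagents that add atoms: none
Why: Iodine-catalysed oxidative cyclisation: 6-endo oxa-Michael closure to the flavanone, α-iodination and loss of HI give the flavone while DMSO reoxidises HI to I2; ring A has no free CH to iodinate.

Step 7
Reactants: 12 2-[4-(benzyloxy)-3,5-dimethoxyphenyl]-5,6,7,8-tetramethoxy-4H-chromen-4-one
Product: 13 2-(4-hydroxy-3,5-dimethoxyphenyl)-5,6,7,8-tetramethoxy-4H-chromen-4-one
Conditions: H2 (1 atm), 10 % Pd/C, EtOAc/MeOH 1:1, rt, 2 h (stop at full conversion)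
Reagents that add atoms: none
Why: Catalytic hydrogenolysis cleaves the benzylic C–O bond cleanly, and at 1 atm and room temperature the conjugated C2=C3 bond and carbonyl of the flavone are not reduced.

Step 8
Reactants: 13 2-(4-hydroxy-3,5-dimethoxyphenyl)-5,6,7,8-tetramethoxy-4H-chromen-4-one
Product: 15 5,4'-dihydroxy-6,7,8,3',5'-pentamethoxyflavone, via boron chelate 14 (not isolated)
Conditions: BCl3 (1 M in CH2Cl2, 3 equiv), CH2Cl2, −20 to 0 °C, 2 h; then 1 M HCl/MeOH, rt
Reagents that add atoms: none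
Why: Chelation-controlled Lewis-acid demethylation: BCl3 bound to the C4 carbonyl activates only the peri 5-OMe for chloride attack on its methyl group and locks the product as a six-membered O–B–O chelate, so the other five methoxy groups stay intact at or below 0 °C.

## Compound list

1 | 3,4,5-trimethoxyphenol | COc1cc(O)cc(OC)c1OC | starting material
2 | O,O-difluoroboron chelate of 3 (2,2-difluoro-5,6,7-trimethoxy-4-methyl-1,3,2-benzodioxaborinine; boron bridges the phenolic and carbonyl oxygens; not isolated) | CC1=[O+][B-](F)(F)Oc2cc(OC)c(OC)c(OC)c12 | intermediate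
3 | 1-(6-hydroxy-2,3,4-trimethoxyphenyl)ethanone | CC(=O)c1c(O)cc(OC)c(OC)c1OC | intermediate
4 | 1-(3-bromo-2-hydroxy-4,5,6-trimethoxyphenyl)ethanone | CC(=O)c1c(O)c(Br)c(OC)c(OC)c1OC | intermediate
5 | 1-(2-hydroxy-3,4,5,6-tetramethoxyphenyl)ethanone | CC(=O)c1c(O)c(OC)c(OC)c(OC)c1OC | intermediate
6 | syringaldehyde (4-hydroxy-3,5-dimethoxybenzaldehyde) | COc1cc(C=O)cc(OC)c1O | starting material
7 | 4-(benzyloxy)-3,5-dimethoxybenzaldehyde | COc1cc(C=O)cc(OC)c1OCc1ccccc1 | intermediate
8 | racemic 3-[4-(benzyloxy)-3,5-dimethoxyphenyl]-3-hydroxy-1-(2-hydroxy-3,4,5,6-tetramethoxyphenyl)propan-1-one (aldol adduct; not isolated) | COc1cc(C(O)CC(=O)c2c(O)c(OC)c(OC)c(OC)c2OC)cc(OC)c1OCc1ccccc1 | intermediate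
9 | (E)-3-[4-(benzyloxy)-3,5-dimethoxyphenyl]-1-(2-hydroxy-3,4,5,6-tetramethoxyphenyl)prop-2-en-1-one | COc1cc(/C=C/C(=O)c2c(O)c(OC)c(OC)c(OC)c2OC)cc(OC)c1OCc1ccccc1 | intermediate
10 | racemic 2-[4-(benzyloxy)-3,5-dimethoxyphenyl]-5,6,7,8-tetramethoxy-2,3-dihydro-4H-chromen-4-one (flavanone; not isolated) | COc1cc(C2CC(=O)c3c(OC)c(OC)c(OC)c(OC)c3O2)cc(OC)c1OCc1ccccc1 | intermediate
11 | racemic 2-[4-(benzyloxy)-3,5-dimethoxyphenyl]-3-iodo-5,6,7,8-tetramethoxy-2,3-dihydro-4H-chromen-4-one (C2/C3 relative configuration not controlled; not isolated) | COc1cc(C2Oc3c(OC)c(OC)c(OC)c(OC)c3C(=O)C2I)cc(OC)c1OCc1ccccc1 | intermediate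
12 | 2-[4-(benzyloxy)-3,5-dimethoxyphenyl]-5,6,7,8-tetramethoxy-4H-chromen-4-one | COc1cc(-c2cc(=O)c3c(OC)c(OC)c(OC)c(OC)c3o2)cc(OC)c1OCc1ccccc1 | intermediate
13 | 2-(4-hydroxy-3,5-dimethoxyphenyl)-5,6,7,8-tetramethoxy-4H-chromen-4-one | COc1cc(-c2cc(=O)c3c(OC)c(OC)c(OC)c(OC)c3o2)cc(OC)c1O | intermediate
14 | dichloroboron chelate of the product (boron bridges O5 and the C4 carbonyl oxygen; 4'-oxygen carried as its OBCl2 ester; not isolated) | COc1cc(-c2cc3=[O+][B-](Cl)(Cl)Oc4c(OC)c(OC)c(OC)c(o2)c34)cc(OC)c1OB(Cl)Cl | intermediate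
15 | 5,4'-dihydroxy-6,7,8,3',5'-pentamethoxyflavone (5-hydroxy-2-(4-hydroxy-3,5-dimethoxyphenyl)-6,7,8-trimethoxy-4H-chromen-4-one; achiral) | COc1cc(-c2cc(=O)c3c(O)c(OC)c(OC)c(OC)c3o2)cc(OC)c1O | target

## Step count and risks

Total step count: 8 (steps 1–3 on ring A, step 4 on ring B, steps 5–8 after the union).
Longest linear sequence: 7 steps (1 → 3 → 4 → 5 → 9 → 12 → 13 → 15).

Steps most likely to fail:

Step 3 (copper-catalysed methoxylation). The risk is hydrodebromination back to 3 or a stalled reaction on the crowded bromide flanked by two oxygens. The fallback sets out from 4 and comes back at 5. Palladium-catalysed hydroxylation of 4 (Pd2(dba)3 2 mol %, a zerovalent palladium source, with tBuXPhos 8 mol %, KOH 4 equiv, degassed 1,4-dioxane/H2O 1:1, 100 °C, then HCl) gives the catechol 1-(2,3-dihydroxy-4,5,6-trimethoxyphenyl)ethanone F1. Its 2-OH is tied up in the hydrogen bond to the acetyl carbonyl, so MeI (1.05 equiv) with K2CO3 in acetone at rt methylates only the 3-OH and gives 5.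

Step 6 (I2/DMSO oxidative cyclisation). The risk is partial loss of the 5-methyl or the benzyl group to HI at 120 °C, or stalling at the flavanone. The fallback replaces the chalcone oxidation by a Claisen-condensation route; it sets out from 5 and comes back at 12. Commercial methyl syringate F2 is benzylated (BnBr, K2CO3, DMF, 60 °C) to methyl 4-(benzyloxy)-3,5-dimethoxybenzoate F3. The dianion of 5 (LiN(SiMe3)2, 4 equiv, THF, −78 °C to rt) is acylated by F3 to give, after acidic work-up, 1-[4-(benzyloxy)-3,5-dimethoxyphenyl]-3-(2-hydroxy-3,4,5,6-tetramethoxyphenyl)propane-1,3-dione F4. Cyclodehydration of F4 (AcOH with a trace of H2SO4, 90 °C, 1 h) gives 12 with no oxidant.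

Step 8 (selective 5-O-demethylation). The risk is loss of a ring B methyl next to the borylated 4'-oxygen, or over-demethylation at C6. The fallback masks the phenol first; it sets out from 13 and comes back at 15. Acetylation of 13 (Ac2O, pyridine, rt) gives 2,6-dimethoxy-4-(5,6,7,8-tetramethoxy-4-oxo-4H-chromen-2-yl)phenyl acetate F5. BCl3 (1.5 equiv, CH2Cl2, −20 to 0 °C) then cleaves only the 5-OMe through the dichloroboron chelate of the 5-oxygen and carbonyl F6, which is not isolated. Aqueous HCl work-up gives 4-(5-hydroxy-6,7,8-trimethoxy-4-oxo-4H-chromen-2-yl)-2,6-dimethoxyphenyl acetate F7. Methanolysis of the aryl acetate in F7 (K2CO3, MeOH, rt, 30 min, then dilute HCl) gives 15.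

## Further compounds

F1 | step 3 | 1-(2,3-dihydroxy-4,5,6-trimethoxyphenyl)ethanone | CC(=O)c1c(O)c(O)c(OC)c(OC)c1OC
F2 | step 6 | methyl syringate (methyl 4-hydroxy-3,5-dimethoxybenzoate; commercial) | COc1cc(C(=O)OC)cc(OC)c1O
F3 | step 6 | methyl 4-(benzyloxy)-3,5-dimethoxybenzoate | COc1cc(C(=O)OC)cc(OC)c1OCc1ccccc1
F4 | step 6 | 1-[4-(benzyloxy)-3,5-dimethoxyphenyl]-3-(2-hydroxy-3,4,5,6-tetramethoxyphenyl)propane-1,3-dione | COc1cc(C(=O)CC(=O)c2c(O)c(OC)c(OC)c(OC)c2OC)cc(OC)c1OCc1ccccc1
F5 | step 8 | 2,6-dimethoxy-4-(5,6,7,8-tetramethoxy-4-oxo-4H-chromen-2-yl)phenyl acetate | COc1cc(-c2cc(=O)c3c(OC)c(OC)c(OC)c(OC)c3o2)cc(OC)c1OC(C)=O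
F6 | step 8 | dichloroboron chelate of F7 (boron bridges O5 and the C4 carbonyl oxygen; not isolated) | COc1cc(-c2cc3=[O+][B-](Cl)(Cl)Oc4c(OC)c(OC)c(OC)c(o2)c34)cc(OC)c1OC(C)=O
F7 | step 8 | 4-(5-hydroxy-6,7,8-trimethoxy-4-oxo-4H-chromen-2-yl)-2,6-dimethoxyphenyl acetate | COc1cc(-c2cc(=O)c3c(O)c(OC)c(OC)c(OC)c3o2)cc(OC)c1OC(C)=O
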